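# Total synthesis of 6,8-diacetoxy-1,10-epoxygermacr-4-en-14-al

**Retrosynthesis**
- The target (16) comes from organocatalytic nucleophilic epoxidation of the ring enal C1=C10–C14HO (15), a late step that leaves the C4=C5 alkene untouched.
- The 10-membered ring and the enal form together by an amine-catalysed macrocyclic aldol condensation of dialdehyde 12 (C10–C1 bond, then dehydration).
- The C6/C7/C8 stereotriad comes from an organocatalytic anti cross-aldol of isovaleraldehyde with the (E)-β-methyl enal 5 (C6, C7). A non-chelation Grignard addition then sets C8 (Felkin–Evans, 1,3-anti).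
- Order of ring formation: carbocycle first (macro-aldol), then the epoxide.

**Assumptions**
- 5,5-Dimethoxypentan-2-one and 2-(1,3-dioxolan-2-yl)ethylmagnesium bromide are purchasable.
- The HWE step gives E:Z of about 9:1, and the isomers are separable.
- (R)-Proline gives the (6R,7R) anti aldol. This is inferred from L-proline's known sense of induction for aldehyde acceptors.
- Step 6 proceeds with at least 5:1 dr, which is assumed.
- The (S)-catalyst in Step 12 is the matched enantiomer, which is assumed.

---

## Route

**Step 1**
Reactants: 1 (5,5-dimethoxypentan-2-one); 2 (triethyl phosphonoacetate)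
Product: 3 (ethyl (E)-6,6-dimethoxy-3-methylhex-2-enoate)
Conditions: NaH, THF, 0 °C → rt
Reagents that add atoms: compound 2, CCOC(=O)CP(=O)(OCC)OCC
Why: Horner–Wadsworth–Emmons olefination of the methyl ketone gives the trisubstituted E-enoate, which fixes the E geometry of the future C4=C5 alkene.

**Step 2**
Reactants: 3
Product: 4 ((E)-6,6-dimethoxy-3-methylhex-2-en-1-ol)
Conditions: DIBAL-H (2.5 equiv), CH2Cl2, −78 °C
Reagents that add atoms: none
Why: Exhaustive DIBAL reduction of the ester to the allylic alcohol; the acetal and alkene geometry are untouched.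

**Step 3**
Reactants: 4
Product: 5 ((E)-6,6-dimethoxy-3-methylhex-2-enal)
Conditions: MnO2 (10 equiv), CH2Cl2, rt
Reagents that add atoms: none
Why: Chemoselective allylic alcohol oxidation, with no isomerisation of the E-enal.

**Step 4**
Reactants: 6 (isovaleraldehyde); 5
Product: 7 ((2R,3R,4E)-3-hydroxy-8,8-dimethoxy-5-methyl-2-isopropyloct-4-enal; the C8 aldehyde, C7 bearing iPr, and C6 carbinol in germacrane numbering)
Conditions: (R)-proline (20 mol%), DMF, 4 °C; 6 (3 equiv) added by syringe pump over 10 h to 5
Reagents that add atoms: none (both partners are numbered reactants)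
Why: Enamine-catalysed anti-selective direct cross-aldol (MacMillan type). Slow addition of the donor suppresses its homo-aldol, and the β,β-disubstituted enal reacts 1,2 rather than 1,4. The proline-carboxylic-acid-directed enamine face sets C6 (R) and C7 (anti), the first stereocentres.

**Step 5**
Reactants: 7
Product: 8 (the C6-OTBS ether of 7)
Conditions: TBSOTf, 2,6-lutidine, CH2Cl2, −78 °C
Reagents that add atoms: TBSOTf, CC(C)(C)[Si](C)(C)OS(=O)(=O)C(F)(F)F
Why: Silylation blocks the hydroxyl. It prevents chelation and retro-aldol or dehydration in the next step, and creates the non-chelating β-silyloxy aldehyde.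

**Step 6**
Reactants: 8; 9 (2-(1,3-dioxolan-2-yl)ethylmagnesium bromide)
Product: 10 (C8 secondary alcohol carrying the CH2CH2-dioxolane chain)
Conditions: 9 (2 equiv), THF, −78 → −40 °C; NH4Cl (aq)
Reagents that add atoms: compound 9, [Mg](Br)CCC1OCCO1
Why: Grignard addition to an α,β-anti β-silyloxy aldehyde. The Felkin–Anh preference (1,2-syn) and the Evans polar model for the OTBS group (1,3-anti) reinforce each other, giving the C8 configuration.

**Step 7**
Reactants: 10
Product: 11 (C8 acetate of 10)
Conditions: Ac2O, pyridine, DMAP (cat.), CH2Cl2, rt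
Reagents that add atoms: Ac2O, CC(=O)OC(C)=O
Why: Standard acylation installs the C8 acetate of the target.

**Step 8**
Reactants: 11
Product: 12 (dialdehyde; C1 and C14 aldehydes, C6-OTBS, C8-OAc)
Conditions: TMSOTf, 2,2′-bipyridyl, CH2Cl2, 0 °C; then H2O
Reagents that add atoms: water, O
Why: Fujioka-type mild acetal-to-aldehyde deprotection of both the dimethyl acetal and the dioxolane. It avoids aqueous strong acid, which could ionise the allylic silyl ether, and TBS ether and acetate are expected to survive.

**Step 9**
Reactants: 12
Product: 13 (macrocyclic enal; 10-membered ring with the 4E alkene, the ring-cis C1=C10 enal, 6-OTBS and 8-OAc)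
Conditions: pyrrolidine (20 mol%), AcOH (20 mol%), MeCN, 50 °C, 12 is added by syringe pump over 12 h to a final concentration of about 2 mM
Reagents that add atoms: none
Why: Amine-catalysed intramolecular aldol condensation, with ring closure by enamine C10 attacking C1, then iminium-mediated E1cB dehydration. No new stereocentre is formed.
Proposed new method: Enamine/iminium-catalysed aldol condensation used as a macrocyclisation to a 10-membered carbocycle. The closest known reaction is the pyrrolidine- or proline-catalysed cyclisation of 1,5- and 1,6-dialdehydes to cycloalkene carbaldehydes (Hajos–Parrish-type). The E-trisubstituted C4=C5 alkene and the C6/C7/C8 array should hold C1 and C10 close transannularly, as in germacradiene conformers. Irreversible dehydration drives the reversible aldol. E1cB dehydration gives the E-enal (CHO trans to C2), which is exactly the ring-cis C2/C9 geometry the target epoxide requires. The regiochemical alternative (C2-enamine attacking C14) would give a skipped 1,4-diene ring with an exocyclic enal, which is expected to be less favourable.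

**Step 10**
Reactants: 13
Product: 14 (C6 free alcohol)
Conditions: HF·pyridine, pyridine, THF, 0 °C → rt
Reagents that add atoms: none (H replaces Si)
Why: Buffered fluoride removes the TBS group without acyl migration or base-induced enal damage. The next step follows immediately.

**Step 11**
Reactants: 14
Product: 15 (6,8-diacetoxy-germacra-1(10),4-dien-14-al)
Conditions: Ac2O, pyridine, DMAP (cat.), CH2Cl2, rt
Reagents that add atoms: Ac2O, CC(=O)OC(C)=O
Why: Acylation installs the C6 acetate (allylic secondary alcohol, no stereochemical change).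

**Step 12**
Reactants: 15
Product: 16 (target)
Conditions: (S)-α,α-bis[3,5-bis(trifluoromethyl)phenyl]prolinol TMS ether (20 mol%), 35% aq. H2O2 (3 equiv), CH2Cl2/EtOH, rt
Reagents that add atoms: hydrogen peroxide, OO
Why: Jørgensen–Hayashi iminium-catalysed nucleophilic (Weitz–Scheffer-type) epoxidation. HOO⁻ adds to C1 of the iminium and closes onto C10, giving a syn (cis-ring) epoxide from the E-enal. The catalyst face sets C1/C10. It is chemoselective for the enal over the electron-rich C4=C5 alkene and over the acetates. This is known reactivity applied to an untested macrocyclic α,β-disubstituted enal.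

---

## Compound list

1 | 5,5-dimethoxypentan-2-one | COC(OC)CCC(C)=O | starting material
2 | triethyl phosphonoacetate | CCOC(=O)CP(=O)(OCC)OCC | starting material
3 | ethyl (E)-6,6-dimethoxy-3-methylhex-2-enoate | CCOC(=O)/C=C(\C)CCC(OC)OC | intermediate
4 | (E)-6,6-dimethoxy-3-methylhex-2-en-1-ol | OC/C=C(\C)CCC(OC)OC | intermediate
5 | (E)-6,6-dimethoxy-3-methylhex-2-enal | O=C/C=C(\C)CCC(OC)OC | intermediate
6 | isovaleraldehyde | CC(C)CC=O | starting material
7 | (2R,3R,4E)-anti-aldol: 3-hydroxy-8,8-dimethoxy-5-methyl-2-isopropyloct-4-enal | O=C[C@H](C(C)C)[C@H](O)/C=C(\C)CCC(OC)OC | intermediate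
8 | 3-OTBS ether of 7 | O=C[C@H](C(C)C)[C@H](O[Si](C)(C)C(C)(C)C)/C=C(\C)CCC(OC)OC | intermediate
9 | 2-(1,3-dioxolan-2-yl)ethylmagnesium bromide | [Mg](Br)CCC1OCCO1 | starting material
10 | Grignard adduct (C8-OH, C6-OTBS, two acetals) | C1COC(O1)CC[C@@H](O)[C@H](C(C)C)[C@H](O[Si](C)(C)C(C)(C)C)/C=C(\C)CCC(OC)OC | intermediate
11 | C8-acetate of 10 | C1COC(O1)CC[C@@H](OC(C)=O)[C@H](C(C)C)[C@H](O[Si](C)(C)C(C)(C)C)/C=C(\C)CCC(OC)OC | intermediate
12 | dialdehyde (C6-OTBS, C8-OAc) | O=CCC/C(C)=C/[C@@H](O[Si](C)(C)C(C)(C)C)[C@@H](C(C)C)[C@H](OC(C)=O)CCC=O | intermediate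
13 | macrocyclic enal (6-OTBS, 8-OAc) | CC(C)(C)[Si](C)(C)O[C@@H]1/C=C(\C)CC/C=C(/C=O)C[C@@H](OC(C)=O)[C@@H]1C(C)C | intermediate
14 | 6-hydroxy-8-acetoxy macrocyclic enal | O[C@@H]1/C=C(\C)CC/C=C(/C=O)C[C@@H](OC(C)=O)[C@@H]1C(C)C | intermediate
15 | 6,8-diacetoxy macrocyclic enal | CC(=O)O[C@@H]1/C=C(\C)CC/C=C(/C=O)C[C@@H](OC(C)=O)[C@@H]1C(C)C | intermediate
16 | 6,8-diacetoxy-1,10-epoxygermacr-4-en-14-al | CC(=O)O[C@@H]1/C=C(\C)CC[C@H]2O[C@@]2(C=O)C[C@@H](OC(C)=O)[C@@H]1C(C)C | target

**Total steps:** 12.
**Longest linear sequence:** 12 (1 → 3 → 4 → 5 → 7 → 8 → 10 → 11 → 12 → 13 → 14 → 15 → 16; isovaleraldehyde and the Grignard reagent are purchased).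

## Three steps most likely to fail

1. **Step 9, macrocyclic aldol condensation (the new step).** It may give oligomers or the C2/C14 regioisomer.
   - Fallback: re-cut the ring as an intramolecular Masamune–Roush HWE (LiCl/DBU, about 1 mM). The C1 aldehyde is closed onto a C10 phosphonoacetate (C14 ester) built by alkylating triethyl phosphonoacetate. The ring ester is then taken to enal 13 by DIBAL and MnO2.
2. **Step 6, C8 diastereoselectivity.** The α-isopropyl group may erode the Felkin/Evans preference.
   - Fallback: reagent-controlled allylation of 8 with (–)- or (+)-Ipc2B-allyl (Brown). The terminal alkene is then converted to the C14 aldehyde by 9-BBN hydroboration, oxidation and Dess–Martin.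
3. **Step 12, epoxide face selectivity and reactivity.** The α-branched macrocyclic enal may form the iminium slowly, or the catalyst may be mismatched.
   - Fallback: Luche reduction of 15 to the allylic alcohol, then Sharpless asymmetric epoxidation (Ti(OiPr)4, tartrate, TBHP), then Dess–Martin oxidation to 16.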